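## The problem

Target 24 is galangin (3,5,7-trihydroxyflavone) whose C8 carries C3 of a 1-(4-hydroxy-3-methoxyphenyl)-7-phenylheptan-5-one chain. This benzylic methine is the only stereocentre and is R. Ring A is a fully substituted phloroglucinol nucleus fused to pyranone ring C, and the chain must end on C8, not C6. Because 5-hydroxyflavones can exchange 6- and 8-substituents by acid-induced opening and reclosure of ring C (Wessely–Moser rearrangement), the position has to follow from the way ring C is built. The stereocentre has no neighbour to take its configuration from and none to pass it to, so it must be set by a chiral catalyst or auxiliary and then only preserved. It is benzylic to a very electron-rich ring and β to a ketone, which rules out strong acid and forcing base once it exists. Other fragile points are the δ-keto phenol formed by the C7 hydroxyl and the chain ketone (hemiketal equilibrium, dehydration to a 4H-chromene), the oxidisable phenols, and the enolisable ketone, which excludes organolithium and hydride reagents late on. The feature that opens the route is that ring C consists only of C4 (a carbonyl carbon), C3 and the phenyl-bearing C2, bridging C4a and O1: these atoms are carbon monoxide and phenylacetylene, and what remains is an o-iodophenol with iodine on C4a and hydroxyl on C8a. That ring A precursor, a 2-alkyl-5-(benzyloxy)resorcinol, has a local mirror plane through the future C8 and C5, so mono-iodination can give only one compound, and in the iodide only the future O1 is ortho to the new acyl group.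

## Retrosynthesis

**24 to 23.** The three O–benzyl bonds (O5, O7 and the guaiacyl oxygen) are cut. Benzyl is preferred to methyl because selective demethylation beside the guaiacyl methoxy group would be unreliable, whereas one hydrogenolysis removes all three. The precursor 23 has the full skeleton; the forward step must only spare the C2=C3 bond and the ketone.

**23 to 21.** The C3–O bond is cut. C3 comes from an alkyne carbon and arrives as CH, so the hydroxyl is added by epoxidation of C2=C3 with a neutral dioxirane and acid isomerisation of epoxide 22. The alternative, C3 metalation and borylation, is incompatible with the free ketone. Precursor 21 is a plain flavone; the oxidant must not touch the benzylic positions or the ketone.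

**21 to 20.** The O7–benzyl bond is cut. The key step necessarily leaves O7 free, because it is the twin of the hydroxyl that becomes O1. It is the only acidic hydroxyl in 20, so its alkylation needs no selectivity.

**20 to 15, 16 and 17 (key disconnection).** C4a–C4, C4–C3 and O1–C2 are cut, removing ring C and nine carbons at once. Diketone cyclodehydration (Baker–Venkataraman) or chalcone routes need strong base or aldol chemistry that the chain ketone would join, and they begin from an o-hydroxyacetophenone that is harder to make regiochemically pure. Iodoresorcinol 15 needs only phenylacetylene 16 and carbon monoxide 17. The forward reaction must insert 17 before the alkyne is transferred, close ring C in the 6-endo sense, and tolerate two free phenols and a ketone.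

**15 to 14.** The C4a–I bond is cut. Resorcinol 14 is mirror-symmetric about the axis through the alkyl-bearing carbon and the benzyloxy carbon, so either free position gives 15. The forward step only has to stop at mono-substitution.

**14 to 7 and 12.** The bond between the benzylic carbon and the ketone α-methylene is cut, and with it the stereocentre. Carbinol 7 ionises to o-quinone methide 13; β-keto acid 12 is a regiodefined enolate equivalent whose carboxyl group marks the nucleophilic carbon and is lost by decarboxylation. A Friedel–Crafts union of an unsubstituted ring A nucleus with an enone would also attack between hydroxyl and benzyloxy groups, and an aryl-metal conjugate addition would need a hindered 2,6-dioxygenated aryl nucleophile with protected phenols. Here the former aldehyde carbon fixes the site. Precursor 7 is racemic and has no stereochemical demand; the forward step needs face selection by a chiral phosphoric acid and must outrun self-condensation of 13.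

**7 to 2 and 6 (from 5).** The benzylic C–C bond is cut as a Grignard addition to aldehyde 2. This is shorter than acylation followed by reduction, which tends to over-reduce phloroglucinol ketones. Both partners are simple; the forward step must cope with two acidic phenols.

**Fragments.** Aldehyde 2 comes from 1 by one O–benzyl bond. Bromide 5 comes from 3 through 4 (O–benzyl, then C–Br). Acid 12 comes from ester 11, which is assembled from acid chloride 8 and Meldrum's acid 9 through 10.

## Roads not taken

**Alternative 1: ring A by Wolff shift, ketene cycloaddition and electrocyclisation.**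
- **Cut:** C8–C8a, C5–C6, C7–C8 and C5–C4a, with ring C present from the start as a pyranone.
- **Forward step:** irradiation of diazo ketone A1 gives a pyranonyl alkyl ketene by Wolff rearrangement; silyloxyalkyne A2 adds [2+2]; on warming the cyclobutenone opens and the dienylketene closes onto C4a to give A3 (Danheiser benzannulation).
- **Merits:** the C3 oxygen is carried from the beginning and the three ring A oxygens arrive differentiated. In this respect it is better than the chosen plan, which must oxidise a finished flavone (21 to 23) and benzylate O7 separately.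
- **Weak points:** the carbene centre of A1 is next to the stereogenic C–H, so 1,2-hydrogen shift to an enone competes with the Wolff shift and would erase the stereocentre. The 4-pyranone absorbs where the diazo ketone is photolysed. The ketene carries a branched substituent that slows the cycloaddition. The stereocentre still has to be made separately, and A1 needs a long linear sequence.
- **Comparison:** the chosen plan buys ring A intact and reaches 20 in nine steps from commercial materials, at the price of one late oxidation.

**Alternative 2: ring C by aryne insertion.**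
- **Cut:** O1–C8a, C4–C4a and O1–C2.
- **Forward step:** fluoride turns silylaryl triflate A4 into an aryne; the carboxylate of phenylpropiolic acid A5 adds through oxygen at C8a; the aryl anion at C4a takes the acyl group; the phenoxide closes on the ynone to give A6.
- **Merits:** no palladium and no carbon monoxide, no free phenols in the key step, and O5 and O7 are both benzylated on arrival, which saves the step 20 to 21.
- **Weak points:** A4 is a hexasubstituted benzene with adjacent silyl and triflate groups next to the branched chain, and needs many steps where 15 needs one iodination. The benzyloxy group at C5 directs the carboxylate to C8a, but that carbon is flanked by the bulky chain. Without a secondary amine nothing steers the closure away from the 5-exo (aurone) mode. The ketone must be masked.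
- **Comparison:** the endgames are the same, since both need the late C3 oxidation. The chosen plan has the easier precursor and a regiochemistry decided by symmetry; the aryne route would be preferable only if palladium chemistry failed on the free iodoresorcinol.

**Alternative 3: ring A folded from a pyranone-masked polyketide chain.**
- **Cut:** C4a–C5.
- **Forward step:** an amidine or magnesium alkoxide base converts β-keto ester A7 into its vinylogous enolate; C4a attacks the ester carbonyl and enolisation aromatises to A8.
- **Merits:** biomimetic; the C3 oxygen is in place; both ring A hydroxyls emerge free. The endgame (ketal hydrolysis and hydrogenolysis) is shorter than that of the chosen plan.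
- **Weak points:** A7 is a 3,5-dioxo ester attached to the pyranone through a carbon bearing the branched chain, and is laborious to assemble. Under the same bases such esters lactonise through oxygen to 4-hydroxy-2-pyranones, which competes directly with the C-acylation.
- **Comparison:** the chosen plan has the longer endgame but a short, convergent front end and a ring closure with no competing cyclisation mode of comparable ease.

Key step: step 9

## Route

The enantiomer of the phosphoric acid that delivers the (R)-configured centre is used in step 7.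

Remark: compounds 14, 15, 20 and 24 are named and drawn as open-chain δ-keto phenols. Each may equilibrate with a cyclic hemiketal, which leads to the same products.

Step 1
Reactants: 1 2,4,6-trihydroxybenzaldehyde
Product: 2 4-(benzyloxy)-2,6-dihydroxybenzaldehyde
Conditions: BnBr (1.0 equiv), NaHCO3, KI (cat.), MeCN, 60 °C
Reagents that add atoms: benzyl bromide, BrCc1ccccc1
Why: Williamson etherification under bicarbonate; the 4-hydroxyl, para to the formyl group and not flanking it, is the most acidic and least hindered, while the two ortho hydroxyls share the hydrogen bond to the carbonyl oxygen. The product keeps the mirror plane on which step 8 relies.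

Step 2
Reactants: 3 homovanillyl alcohol
Product: 4 2-[4-(benzyloxy)-3-methoxyphenyl]ethan-1-ol
Conditions: BnBr, K2CO3, acetone, reflux
Reagents that add atoms: benzyl bromide, BrCc1ccccc1
Why: Phenol-selective Williamson etherification; carbonate deprotonates only the phenol, so the primary alcohol is untouched.

Step 3
Reactants: 4 2-[4-(benzyloxy)-3-methoxyphenyl]ethan-1-ol
Product: 5 1-(benzyloxy)-4-(2-bromoethyl)-2-methoxybenzene
Conditions: CBr4, PPh3, CH2Cl2, 0 °C to rt
Reagents that add atoms: carbon tetrabromide, BrC(Br)(Br)Br
Why: Appel bromination of a primary alcohol under neutral conditions that leave the aryl benzyl ether intact.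

Step 4
Reactants: 5 1-(benzyloxy)-4-(2-bromoethyl)-2-methoxybenzene; 2 4-(benzyloxy)-2,6-dihydroxybenzaldehyde
Product: 7 5-(benzyloxy)-2-{3-[4-(benzyloxy)-3-methoxyphenyl]-1-hydroxypropyl}benzene-1,3-diol (racemic), via arylethylmagnesium bromide 6 (not isolated)
Conditions: Mg, THF, rt to 40 °C (gives 6); 2 pre-treated with i-PrMgCl (2.0 equiv), THF, −40 °C; then 6 (1.3 equiv), −40 to 0 °C; pH 7 phosphate buffer, 0 °C; used without storage
Reagents that add atoms: none
Why: Grignard formation and 1,2-addition to an aldehyde; i-PrMgCl first converts both phenols into magnesium phenoxides by fast proton transfer, so only a small excess of 6 is needed, and the chelated magnesium phenoxide aldehyde accepts the reagent as salicylaldehydes do. The carbinol centre is racemic and is erased in step 7.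

Step 5
Reactants: 8 3-phenylpropanoyl chloride; 9 Meldrum's acid
Product: 11 tert-butyl 3-oxo-5-phenylpentanoate, via acyl Meldrum's acid 10 (not isolated)
Conditions: pyridine, CH2Cl2, 0 °C to rt; then t-BuOH, toluene, reflux
Reagents that add atoms: tert-butanol, CC(C)(C)O
Why: C-acylation of Meldrum's acid, then thermal fragmentation to an acylketene that tert-butanol traps; a standard two-carbon homologation of an acid chloride to a β-keto ester.

Step 6
Reactants: 11 tert-butyl 3-oxo-5-phenylpentanoate
Product: 12 3-oxo-5-phenylpentanoic acid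
Conditions: CF3CO2H, CH2Cl2, 0 °C; evaporated cold and used at once
Reagents that add atoms: none
Why: Acid-mediated cleavage of the tert-butyl ester with loss of isobutene, without the heat that would decarboxylate the β-keto acid.

Step 7
Reactants: 7 5-(benzyloxy)-2-{3-[4-(benzyloxy)-3-methoxyphenyl]-1-hydroxypropyl}benzene-1,3-diol; 12 3-oxo-5-phenylpentanoic acid
Product: 14 (5R)-5-[4-(benzyloxy)-2,6-dihydroxyphenyl]-7-[4-(benzyloxy)-3-methoxyphenyl]-1-phenylheptan-3-one, via o-quinone methide 13 (not isolated)
Conditions: 3,3'-bis(2,4,6-triisopropylphenyl)-1,1'-binaphthyl-2,2'-diyl hydrogen phosphate (TRIP, 10 mol %, the enantiomer that delivers 14), 12 (3 equiv), 4 Å molecular sieves, toluene, 0 °C to rt, 7 added slowly; then 40 °C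
Reagents that add atoms: none
Why: Chiral phosphoric acid catalysed decarboxylative alkylation of a β-keto acid with an o-quinone methide generated in situ from an o-hydroxybenzylic alcohol; the acid dehydrates 7 to 13, holds the carbonyl oxygen of 13 and the enol of 12 in one hydrogen-bonded assembly, and loss of CO2 makes the addition irreversible. The new centre is set by the catalyst, which shields one face of the exocyclic carbon of 13; it is expected to bind at the oxygen on the side of the alkylidene hydrogen, and both hydroxyls of 7 give the same 13 because of the mirror plane.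

Step 8
Reactants: 14 (5R)-5-[4-(benzyloxy)-2,6-dihydroxyphenyl]-7-[4-(benzyloxy)-3-methoxyphenyl]-1-phenylheptan-3-one
Product: 15 (5R)-5-[4-(benzyloxy)-2,6-dihydroxy-3-iodophenyl]-7-[4-(benzyloxy)-3-methoxyphenyl]-1-phenylheptan-3-one
Conditions: N-iodosuccinimide (1.0 equiv), CH2Cl2, −40 °C, dark
Reagents that add atoms: N-iodosuccinimide, O=C1CCC(=O)N1I
Why: Electrophilic aromatic iodination; the two free positions of the resorcinol are equivalent through the local mirror plane, so one equivalent at low temperature gives a single mono-iodide. The resorcinol ring is far more reactive than the dialkoxyphenyl ring, and the ketone is inert to the neutral reagent.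

Step 9
Reactants: 15 (5R)-5-[4-(benzyloxy)-2,6-dihydroxy-3-iodophenyl]-7-[4-(benzyloxy)-3-methoxyphenyl]-1-phenylheptan-3-one; 16 phenylacetylene; 17 carbon monoxide
Product: 20 5-(benzyloxy)-8-{(3R)-1-[4-(benzyloxy)-3-methoxyphenyl]-5-oxo-7-phenylheptan-3-yl}-7-hydroxy-2-phenyl-4H-chromen-4-one, via aryl ynone 18 (not isolated), via β-amino enone 19 (not isolated)
Conditions: PdCl2(PPh3)2 (5 mol %), 16 (1.5 equiv), 17 (1 atm, balloon), Et2NH–DMF, 60 °C
Reagents that add atoms: none
Why: The divalent palladium precatalyst PdCl2(PPh3)2 is reduced in situ to zerovalent palladium, which adds oxidatively to the C4a–I bond of 15; 17 inserts to give the aroylpalladium species, and amine-assisted transfer of 16 followed by reductive elimination gives ynone 18 (C4a–C4 and C4–C3). Diethylamine adds reversibly to 18 to give β-amino enone 19, and the C8a hydroxyl then attacks C2 and expels the amine (O1–C2), so ring C closes in the 6-endo mode (6-endo-dig on 18 directly, or 6-endo-trig addition–elimination through 19); this is why a secondary amine gives the flavone and not the 5-exo aurone. The closest known reaction type is the palladium-catalysed carbonylative Sonogashira coupling and cyclisation of o-iodophenols with terminal alkynes to flavones. No stereocentre is formed, and the existing benzylic centre is remote from the reacting atoms and has no acidic hydrogen. The step needs carbonylative rather than direct coupling (which would end in a 2-phenylbenzofuran); the electron-rich, doubly ortho-substituted aryl–palladium bond, into which 17 inserts readily, and the absence of copper secure this. It also needs a single regiochemistry, secured because only the C8a hydroxyl is ortho to the acyl group: O5 is benzylated and the other hydroxyl is para. The chain ketone and its hemiketals only equilibrate under these conditions, and the benzyl ethers are inert.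

Step 10
Reactants: 20 5-(benzyloxy)-8-{(3R)-1-[4-(benzyloxy)-3-methoxyphenyl]-5-oxo-7-phenylheptan-3-yl}-7-hydroxy-2-phenyl-4H-chromen-4-one
Product: 21 5,7-bis(benzyloxy)-8-{(3R)-1-[4-(benzyloxy)-3-methoxyphenyl]-5-oxo-7-phenylheptan-3-yl}-2-phenyl-4H-chromen-4-one
Conditions: BnBr, K2CO3, DMF, rt to 40 °C
Reagents that add atoms: benzyl bromide, BrCc1ccccc1
Why: Williamson etherification of the only phenol, the acidic O7 hydroxyl (a vinylogous acid); carbonate does not alkylate the ketone.

Step 11
Reactants: 21 5,7-bis(benzyloxy)-8-{(3R)-1-[4-(benzyloxy)-3-methoxyphenyl]-5-oxo-7-phenylheptan-3-yl}-2-phenyl-4H-chromen-4-one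
Product: 23 5,7-bis(benzyloxy)-8-{(3R)-1-[4-(benzyloxy)-3-methoxyphenyl]-5-oxo-7-phenylheptan-3-yl}-3-hydroxy-2-phenyl-4H-chromen-4-one, via flavone 2,3-epoxide 22 (not isolated)
Conditions: dimethyldioxirane (acetone solution, 3–4 equiv), CH2Cl2, 0 °C to rt, dark; evaporation; then p-TsOH·H2O (cat.), CH2Cl2, rt
Reagents that add atoms: dimethyldioxirane, CC1(C)OO1
Why: Dioxirane epoxidation of the C2=C3 enol ether bond of a flavone, then acid opening at C2 (cation stabilised by O1 and the phenyl group) and loss of H3 to the flavonol; a known route from protected flavones to 3-hydroxyflavones. The neutral oxidant does not cause Baeyer–Villiger oxidation of the ketone, and both epoxide diastereomers of 22 converge on 23.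

Step 12
Reactants: 23 5,7-bis(benzyloxy)-8-{(3R)-1-[4-(benzyloxy)-3-methoxyphenyl]-5-oxo-7-phenylheptan-3-yl}-3-hydroxy-2-phenyl-4H-chromen-4-one
Product: 24 3,5,7-trihydroxy-8-[(3R)-1-(4-hydroxy-3-methoxyphenyl)-5-oxo-7-phenylheptan-3-yl]-2-phenyl-4H-chromen-4-one
Conditions: H2 (1 atm), Pd/C (10 %), EtOAc–MeOH, rt
Reagents that add atoms: none
Why: Catalytic hydrogenolysis of three aryl benzyl ethers; the flavonol double bond and the dialkyl ketone are not reduced under these mild conditions, and the stereocentre is untouched.

## Compound list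

1 | 2,4,6-trihydroxybenzaldehyde | O=Cc1c(O)cc(O)cc1O | starting material
2 | 4-(benzyloxy)-2,6-dihydroxybenzaldehyde | O=Cc1c(O)cc(OCc2ccccc2)cc1O | intermediate
3 | homovanillyl alcohol (4-(2-hydroxyethyl)-2-methoxyphenol) | COc1cc(CCO)ccc1O | starting material
4 | 2-[4-(benzyloxy)-3-methoxyphenyl]ethan-1-ol | COc1cc(CCO)ccc1OCc1ccccc1 | intermediate
5 | 1-(benzyloxy)-4-(2-bromoethyl)-2-methoxybenzene | COc1cc(CCBr)ccc1OCc1ccccc1 | intermediate
6 | {2-[4-(benzyloxy)-3-methoxyphenyl]ethyl}magnesium bromide | COc1cc(CC[Mg]Br)ccc1OCc1ccccc1 | intermediate (not isolated)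
7 | 5-(benzyloxy)-2-{3-[4-(benzyloxy)-3-methoxyphenyl]-1-hydroxypropyl}benzene-1,3-diol, racemic | COc1cc(CCC(O)c2c(O)cc(OCc3ccccc3)cc2O)ccc1OCc1ccccc1 | intermediate
8 | 3-phenylpropanoyl chloride | O=C(Cl)CCc1ccccc1 | starting material
9 | Meldrum's acid (2,2-dimethyl-1,3-dioxane-4,6-dione) | CC1(C)OC(=O)CC(=O)O1 | starting material
10 | 5-(1-hydroxy-3-phenylpropylidene)-2,2-dimethyl-1,3-dioxane-4,6-dione | CC1(C)OC(=O)C(=C(O)CCc2ccccc2)C(=O)O1 | intermediate (not isolated)
11 | tert-butyl 3-oxo-5-phenylpentanoate | CC(C)(C)OC(=O)CC(=O)CCc1ccccc1 | intermediate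
12 | 3-oxo-5-phenylpentanoic acid | OC(=O)CC(=O)CCc1ccccc1 | intermediate
13 | 3-(benzyloxy)-6-{3-[4-(benzyloxy)-3-methoxyphenyl]propylidene}-5-hydroxycyclohexa-2,4-dien-1-one (alkylidene geometry not fixed; the two oxygen termini exchange roles by proton transfer) | COc1cc(CCC=C2C(=O)C=C(OCc3ccccc3)C=C2O)ccc1OCc1ccccc1 | intermediate (not isolated)
14 | (5R)-5-[4-(benzyloxy)-2,6-dihydroxyphenyl]-7-[4-(benzyloxy)-3-methoxyphenyl]-1-phenylheptan-3-one | COc1cc(CC[C@H](CC(=O)CCc2ccccc2)c2c(O)cc(OCc3ccccc3)cc2O)ccc1OCc1ccccc1 | intermediate
15 | (5R)-5-[4-(benzyloxy)-2,6-dihydroxy-3-iodophenyl]-7-[4-(benzyloxy)-3-methoxyphenyl]-1-phenylheptan-3-one | COc1cc(CC[C@H](CC(=O)CCc2ccccc2)c2c(O)cc(OCc3ccccc3)c(I)c2O)ccc1OCc1ccccc1 | intermediate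
16 | phenylacetylene | C#Cc1ccccc1 | starting material
17 | carbon monoxide | [C-]#[O+] | starting material
18 | (5R)-5-[4-(benzyloxy)-2,6-dihydroxy-3-(3-phenylprop-2-ynoyl)phenyl]-7-[4-(benzyloxy)-3-methoxyphenyl]-1-phenylheptan-3-one | COc1cc(CC[C@H](CC(=O)CCc2ccccc2)c2c(O)cc(OCc3ccccc3)c(C(=O)C#Cc3ccccc3)c2O)ccc1OCc1ccccc1 | intermediate (not isolated)
19 | (5R)-5-{4-(benzyloxy)-3-[3-(diethylamino)-3-phenylprop-2-enoyl]-2,6-dihydroxyphenyl}-7-[4-(benzyloxy)-3-methoxyphenyl]-1-phenylheptan-3-one (enamine double bond geometry not fixed) | COc1cc(CC[C@H](CC(=O)CCc2ccccc2)c2c(O)cc(OCc3ccccc3)c(C(=O)C=C(N(CC)CC)c3ccccc3)c2O)ccc1OCc1ccccc1 | intermediate (not isolated)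
20 | 5-(benzyloxy)-8-{(3R)-1-[4-(benzyloxy)-3-methoxyphenyl]-5-oxo-7-phenylheptan-3-yl}-7-hydroxy-2-phenyl-4H-chromen-4-one | COc1cc(CC[C@H](CC(=O)CCc2ccccc2)c2c(O)cc(OCc5ccccc5)c3c(=O)cc(-c4ccccc4)oc23)ccc1OCc1ccccc1 | intermediate
21 | 5,7-bis(benzyloxy)-8-{(3R)-1-[4-(benzyloxy)-3-methoxyphenyl]-5-oxo-7-phenylheptan-3-yl}-2-phenyl-4H-chromen-4-one | COc1cc(CC[C@H](CC(=O)CCc2ccccc2)c2c(OCc6ccccc6)cc(OCc5ccccc5)c3c(=O)cc(-c4ccccc4)oc23)ccc1OCc1ccccc1 | intermediate
22 | 5,7-bis(benzyloxy)-2,3-epoxy-8-{(3R)-1-[4-(benzyloxy)-3-methoxyphenyl]-5-oxo-7-phenylheptan-3-yl}-2-phenyl-2,3-dihydro-4H-chromen-4-one (both cis-fused epoxide diastereomers) | COc1cc(CC[C@H](CC(=O)CCc2ccccc2)c2c(OCc6ccccc6)cc(OCc5ccccc5)c3C(=O)C4OC4(c7ccccc7)Oc23)ccc1OCc1ccccc1 | intermediate (not isolated)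
23 | 5,7-bis(benzyloxy)-8-{(3R)-1-[4-(benzyloxy)-3-methoxyphenyl]-5-oxo-7-phenylheptan-3-yl}-3-hydroxy-2-phenyl-4H-chromen-4-one | COc1cc(CC[C@H](CC(=O)CCc2ccccc2)c2c(OCc6ccccc6)cc(OCc5ccccc5)c3c(=O)c(O)c(-c4ccccc4)oc23)ccc1OCc1ccccc1 | intermediate
24 | 3,5,7-trihydroxy-8-[(3R)-1-(4-hydroxy-3-methoxyphenyl)-5-oxo-7-phenylheptan-3-yl]-2-phenyl-4H-chromen-4-one | COc1cc(CC[C@H](CC(=O)CCc2ccccc2)c2c(O)cc(O)c3c(=O)c(O)c(-c4ccccc4)oc23)ccc1O | target

## Step count and least certain steps

Total: 12 steps. Longest linear sequence: 9 steps (3, 4, 5, 7, 14, 15, 20, 21, 23, 24; steps 2, 3, 4, 7, 8, 9, 10, 11, 12).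

**Step 9 (key step).**
- What may go wrong: loss of iodine from the very electron-rich aryl iodide by protodeiodination; capture of the aroylpalladium intermediate by diethylamine (amide formation); alkyne transfer before carbon monoxide insertion; inhibition of the catalyst by the chelating resorcinolate.
- Fallback: setting out from 15, both phenols are acetylated (Ac2O, pyridine) to the iodoresorcinol diacetate F1. Copper-free carbonylative Sonogashira coupling of F1 with 16 under 17 (PdCl2(PPh3)2, Et3N, THF, rt), in which no phenol is free, gives the ynone diacetate F2. Diethylamine in ethanol then removes both acetates and closes ring C through 18 and 19, returning to the route at 20. This separates C–C bond formation from ring closure instead of running both as one cascade on the free resorcinol.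

**Step 7.**
- What may go wrong: poor facial selectivity, because 13 has an oxygen substituent on each side of the alkylidene carbon and the catalyst can bind on either side. Self-condensation of 13 with the nucleophilic free ring positions of 7 and 14. Tautomerisation of 13 to an alkenylphenol. Intramolecular Friedel–Crafts closure onto the dialkoxyphenyl ring.
- Fallback: setting out from 2 (and bypassing 7), the phenols are protected (MeOCH2Cl, NaH, DMF) as the bis(methoxymethyl) ether F3. Horner–Wadsworth–Emmons olefination with diethyl {2-oxo-2-[(4R)-2-oxo-4-phenyl-1,3-oxazolidin-3-yl]ethyl}phosphonate (LiCl, i-Pr2NEt, MeCN) gives the N-enoyl oxazolidinone F4. Copper-mediated conjugate addition of 6 (CuBr·SMe2, THF, −40 °C) to the magnesium-chelated imide, anti to the 4-phenyl group, gives the (3R)-configured adduct F5. Transamidation (AlMe3, MeNHOMe·HCl) gives the N-methoxy-N-methylamide F6, and 2-phenylethylmagnesium chloride converts it (Weinreb ketone synthesis) into the protected ketone F7. Mild acid (HCl, MeOH, 40 °C) removes the acetals and returns to the route at 14. Stereocontrol then rests on an auxiliary with a well-established sense of induction.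

**Step 4.**
- What may go wrong: sluggish addition to the doubly deprotonated aldehyde; dehydration of 7 to 13 during work-up, followed by oligomerisation.
- Fallback: setting out from 2, silylation (t-BuMe2SiCl, imidazole, DMF) gives the bis-silyl ether F8. Addition of 6 (1.2 equiv) gives the silyl-protected carbinol F9, which can be purified and stored. Buffered fluoride (Bu4NF, AcOH, THF, 0 °C) releases 7 immediately before step 7.

**Step 1.**
- What may go wrong: loss of regioselectivity (alkylation of an ortho hydroxyl, double alkylation) and C-benzylation of the phloroglucinol nucleus.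
- Fallback: setting out from 1, exhaustive benzylation (BnBr, K2CO3, DMF) gives 2,4,6-tris(benzyloxy)benzaldehyde F10. Chelation-controlled cleavage of the two benzyl ethers ortho to the formyl group (MgBr2·OEt2, toluene–Et2O, reflux) returns to the route at 2.

**Step 11.**
- What may go wrong: slow epoxidation of the electron-poor C2=C3 bond, so that oxidation of benzylic C–H bonds (benzyl ethers, the C8 methine) or of the dialkoxyphenyl ring competes.
- Fallback: setting out from 21, the chain ketone is masked (ethylene glycol, p-TsOH, benzene, reflux) as the dioxolane F11, identical in structure with A6. C3 is metalated and oxidised (LiN(i-Pr)2, THF, −78 °C; B(OMe)3; then H2O2, AcOH) to the 3-hydroxyflavone dioxolane F12. Aqueous acid (HCl, THF) removes the ketal and returns to the route at 23.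

## Further compounds

F1 | step 9 | (5R)-5-[2,6-diacetoxy-4-(benzyloxy)-3-iodophenyl]-7-[4-(benzyloxy)-3-methoxyphenyl]-1-phenylheptan-3-one | COc1cc(CC[C@H](CC(=O)CCc2ccccc2)c2c(OC(C)=O)cc(OCc3ccccc3)c(I)c2OC(C)=O)ccc1OCc1ccccc1
F2 | step 9 | (5R)-5-[2,6-diacetoxy-4-(benzyloxy)-3-(3-phenylprop-2-ynoyl)phenyl]-7-[4-(benzyloxy)-3-methoxyphenyl]-1-phenylheptan-3-one | COc1cc(CC[C@H](CC(=O)CCc2ccccc2)c2c(OC(C)=O)cc(OCc3ccccc3)c(C(=O)C#Cc3ccccc3)c2OC(C)=O)ccc1OCc1ccccc1
F3 | step 7 | 4-(benzyloxy)-2,6-bis(methoxymethoxy)benzaldehyde | COCOc1cc(OCc2ccccc2)cc(OCOC)c1C=O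
F4 | step 7 | (4R)-3-{(2E)-3-[4-(benzyloxy)-2,6-bis(methoxymethoxy)phenyl]prop-2-enoyl}-4-phenyl-1,3-oxazolidin-2-one | COCOc1cc(OCc2ccccc2)cc(OCOC)c1/C=C/C(=O)N1C(=O)OC[C@H]1c1ccccc1
F5 | step 7 | (4R)-3-{(3R)-3-[4-(benzyloxy)-2,6-bis(methoxymethoxy)phenyl]-5-[4-(benzyloxy)-3-methoxyphenyl]pentanoyl}-4-phenyl-1,3-oxazolidin-2-one | COc1cc(CC[C@H](CC(=O)N2C(=O)OC[C@H]2c2ccccc2)c2c(OCOC)cc(OCc3ccccc3)cc2OCOC)ccc1OCc1ccccc1
F6 | step 7 | (3R)-3-[4-(benzyloxy)-2,6-bis(methoxymethoxy)phenyl]-5-[4-(benzyloxy)-3-methoxyphenyl]-N-methoxy-N-methylpentanamide | COc1cc(CC[C@H](CC(=O)N(C)OC)c2c(OCOC)cc(OCc3ccccc3)cc2OCOC)ccc1OCc1ccccc1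
F7 | step 7 | (5R)-5-[4-(benzyloxy)-2,6-bis(methoxymethoxy)phenyl]-7-[4-(benzyloxy)-3-methoxyphenyl]-1-phenylheptan-3-one | COc1cc(CC[C@H](CC(=O)CCc2ccccc2)c2c(OCOC)cc(OCc3ccccc3)cc2OCOC)ccc1OCc1ccccc1
F8 | step 4 | 4-(benzyloxy)-2,6-bis[(tert-butyldimethylsilyl)oxy]benzaldehyde | CC(C)(C)[Si](C)(C)Oc1cc(OCc2ccccc2)cc(O[Si](C)(C)C(C)(C)C)c1C=O
F9 | step 4 | 1-{4-(benzyloxy)-2,6-bis[(tert-butyldimethylsilyl)oxy]phenyl}-3-[4-(benzyloxy)-3-methoxyphenyl]propan-1-ol, racemic | COc1cc(CCC(O)c2c(O[Si](C)(C)C(C)(C)C)cc(OCc3ccccc3)cc2O[Si](C)(C)C(C)(C)C)ccc1OCc1ccccc1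
F10 | step 1 | 2,4,6-tris(benzyloxy)benzaldehyde | O=Cc1c(OCc2ccccc2)cc(OCc2ccccc2)cc1OCc1ccccc1
F11 | step 11 | 5,7-bis(benzyloxy)-8-{(2R)-4-[4-(benzyloxy)-3-methoxyphenyl]-1-[2-(2-phenylethyl)-1,3-dioxolan-2-yl]butan-2-yl}-2-phenyl-4H-chromen-4-one | COc1cc(CC[C@H](CC2(CCc3ccccc3)OCCO2)c2c(OCc6ccccc6)cc(OCc5ccccc5)c3c(=O)cc(-c4ccccc4)oc23)ccc1OCc1ccccc1
F12 | step 11 | 5,7-bis(benzyloxy)-8-{(2R)-4-[4-(benzyloxy)-3-methoxyphenyl]-1-[2-(2-phenylethyl)-1,3-dioxolan-2-yl]butan-2-yl}-3-hydroxy-2-phenyl-4H-chromen-4-one | COc1cc(CC[C@H](CC2(CCc3ccccc3)OCCO2)c2c(OCc6ccccc6)cc(OCc5ccccc5)c3c(=O)c(O)c(-c4ccccc4)oc23)ccc1OCc1ccccc1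
A1 | alternative 1 | 5-(benzyloxy)-2-{(3R)-3-{2-[4-(benzyloxy)-3-methoxyphenyl]ethyl}-2-diazo-4-[2-(2-phenylethyl)-1,3-dioxolan-2-yl]butanoyl}-6-phenyl-4H-pyran-4-one | COc1cc(CC[C@H](CC2(CCc3ccccc3)OCCO2)C(=[N+]=[N-])C(=O)c2cc(=O)c(OCc3ccccc3)c(-c3ccccc3)o2)ccc1OCc1ccccc1
A2 | alternative 1 | (triisopropylsilyloxy)ethyne | C#CO[Si](C(C)C)(C(C)C)C(C)C
A3 | alternative 1 | 3-(benzyloxy)-8-{(2R)-4-[4-(benzyloxy)-3-methoxyphenyl]-1-[2-(2-phenylethyl)-1,3-dioxolan-2-yl]butan-2-yl}-5-hydroxy-2-phenyl-7-[(triisopropylsilyl)oxy]-4H-chromen-4-one | COc1cc(CC[C@H](CC2(CCc3ccccc3)OCCO2)c2c(O[Si](C(C)C)(C(C)C)C(C)C)cc(O)c3c(=O)c(OCc5ccccc5)c(-c4ccccc4)oc23)ccc1OCc1ccccc1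
A4 | alternative 2 | 3,5-bis(benzyloxy)-2-{(2R)-4-[4-(benzyloxy)-3-methoxyphenyl]-1-[2-(2-phenylethyl)-1,3-dioxolan-2-yl]butan-2-yl}-6-(trimethylsilyl)phenyl trifluoromethanesulfonate | COc1cc(CC[C@H](CC2(CCc3ccccc3)OCCO2)c2c(OCc3ccccc3)cc(OCc3ccccc3)c([Si](C)(C)C)c2OS(=O)(=O)C(F)(F)F)ccc1OCc1ccccc1
A5 | alternative 2 | 3-phenylpropiolic acid | OC(=O)C#Cc1ccccc1
A6 | alternative 2 | 5,7-bis(benzyloxy)-8-{(2R)-4-[4-(benzyloxy)-3-methoxyphenyl]-1-[2-(2-phenylethyl)-1,3-dioxolan-2-yl]butan-2-yl}-2-phenyl-4H-chromen-4-one | COc1cc(CC[C@H](CC2(CCc3ccccc3)OCCO2)c2c(OCc3ccccc3)cc(OCc3ccccc3)c3c(=O)cc(-c4ccccc4)oc23)ccc1OCc1ccccc1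
A7 | alternative 3 | methyl (5R)-4-[5-(benzyloxy)-4-oxo-6-phenyl-4H-pyran-2-yl]-7-[4-(benzyloxy)-3-methoxyphenyl]-3-oxo-5-{[2-(2-phenylethyl)-1,3-dioxolan-2-yl]methyl}heptanoate (C4 epimers) | COc1cc(CC[C@H](CC2(CCc3ccccc3)OCCO2)C(C(=O)CC(=O)OC)c2cc(=O)c(OCc3ccccc3)c(-c3ccccc3)o2)ccc1OCc1ccccc1
A8 | alternative 3 | 3-(benzyloxy)-8-{(2R)-4-[4-(benzyloxy)-3-methoxyphenyl]-1-[2-(2-phenylethyl)-1,3-dioxolan-2-yl]butan-2-yl}-5,7-dihydroxy-2-phenyl-4H-chromen-4-one | COc1cc(CC[C@H](CC2(CCc3ccccc3)OCCO2)c2c(O)cc(O)c3c(=O)c(OCc5ccccc5)c(-c4ccccc4)oc23)ccc1OCc1ccccc1
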